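**Retrosynthetic overview**

Labdane locants are used: ring A = C1–C5 and C10, ring B = C5–C10, C17 on C8, C18 (CH3) and C19 (CO2H) on C4, C20 on C10, C11–C12 link C9 to the butenolide.
Target ⇐ (C17 aldehyde to CH2OH, tert-butyl ester removed) ⇐ ring B closed last through the C9–C10 bond: an iron hydride transfers a hydrogen atom to C1 of a ring A cyclohexene, and the tertiary C10 radical adds 6-endo to C9 of a (Z)-2-alkyl enal.
Enabling feature: the quaternary C10 (carrying C20) is bonded to C9, and C8 carries the oxidised carbon C17, so C1=C10 can be the radical donor and C8(CHO)=C9 the acceptor; one operation then sets C10, C9 and C8 and delivers C17 at the aldehyde level.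
Ring A ⇐ catalytic enantioselective Diels–Alder reaction of methacrolein with a 1-alkyl-2-methylbuta-1,3-diene (sets C4 and C5, leaves C1=C10); the diene ⇐ two Wittig reactions on an aldehyde from a Claisen rearrangement that fixes the (Z)-alkene; the Claisen substrate ⇐ Nozaki–Hiyama–Kishi coupling of a butenolide aldehyde.
Order of rings: butenolide (bought as 3-bromofuran-2(5H)-one), then ring A (step 8), then ring B (step 13).

Key step: step 13

Assumption: in step 8 the (S)-configured oxazaborolidinium catalyst is taken to shield the si face of the formyl-bearing carbon of methacrolein, as in the accepted model for 2-substituted acroleins; if the sense proved opposite, the (R)-catalyst would be used with no other change.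

**Route**

Step 1
Reactants: 1 3,3-diethoxyprop-1-ene (acrolein diethyl acetal); 2 3-bromofuran-2(5H)-one
Product: 4 3-(3,3-diethoxypropyl)furan-2(5H)-one, via alkylborane 3 (not isolated)
Conditions: 1, 9-BBN dimer, THF, 0 → 23 °C; then 2, Pd(dppf)Cl2 (5 mol%), AsPh3 (5 mol%), K3PO4 (3 M aq), DMF, 23 °C
Reagents that add atoms: none
Why: 9-BBN adds anti-Markovnikov to the vinyl acetal and the B-alkyl group is transferred to the sp2 C–Br bond in a B-alkyl Suzuki–Miyaura coupling, a reaction type established for α-halo enones and enoates; no stereocentre is formed.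

Step 2
Reactants: 4 3-(3,3-diethoxypropyl)furan-2(5H)-one
Product: 5 3-(2-oxo-2,5-dihydrofuran-3-yl)propanal
Conditions: 1 M HCl (aq), THF, 23 °C
Reagents that add atoms: water, O
Why: Acid-catalysed acetal hydrolysis, to which the butenolide is inert.

Step 3
Reactants: 6 2-bromoprop-2-en-1-ol
Product: 7 [(2-bromoprop-2-en-1-yl)oxy](tert-butyl)dimethylsilane
Conditions: TBSCl, imidazole, CH2Cl2, 0 → 23 °C
Reagents that add atoms: tert-butyldimethylsilyl chloride, CC(C)(C)[Si](C)(C)Cl
Why: Standard silylation of a primary alcohol.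

Step 4
Reactants: 5 3-(2-oxo-2,5-dihydrofuran-3-yl)propanal; 7 [(2-bromoprop-2-en-1-yl)oxy](tert-butyl)dimethylsilane
Product: 8 rac-3-[4-({[tert-butyl(dimethyl)silyl]oxy}methyl)-3-hydroxypent-4-en-1-yl]furan-2(5H)-one
Conditions: CrCl2 (4 equiv), NiCl2 (2 mol%), DMF, 23 °C; aqueous work-up
Reagents that add atoms: none
Why: Nozaki–Hiyama–Kishi coupling, in which the alkenylchromium species adds chemoselectively to the aldehyde and leaves the butenolide untouched; the carbinol centre is racemic and is destroyed in step 5.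

Step 5
Reactants: 8 rac-3-[4-({[tert-butyl(dimethyl)silyl]oxy}methyl)-3-hydroxypent-4-en-1-yl]furan-2(5H)-one
Product: 10 (4Z)-4-({[tert-butyl(dimethyl)silyl]oxy}methyl)-7-(2-oxo-2,5-dihydrofuran-3-yl)hept-4-enal, via allyl vinyl ether 9 (not isolated)
Conditions: ethyl vinyl ether (solvent), Hg(OAc)2 (0.3 equiv), reflux; concentrate; PhMe, 130 °C (sealed tube)
Reagents that add atoms: ethyl vinyl ether, C=COCC
Why: Transfer vinylation followed by a [3,3]-sigmatropic Claisen rearrangement through a chair with the carbinol substituent equatorial, which should place the butenolide-bearing chain trans to the new CH2CH2CHO arm and cis to the CH2OTBS group (4Z), the geometry that later sets C9.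

Step 6
Reactants: 10 (4Z)-4-({[tert-butyl(dimethyl)silyl]oxy}methyl)-7-(2-oxo-2,5-dihydrofuran-3-yl)hept-4-enal
Product: 11 (2E,6Z)-6-({[tert-butyl(dimethyl)silyl]oxy}methyl)-2-methyl-9-(2-oxo-2,5-dihydrofuran-3-yl)nona-2,6-dienal
Conditions: 2-(triphenyl-λ5-phosphanylidene)propanal (1.3 equiv), PhMe, 80 °C
Reagents that add atoms: 2-(triphenyl-λ5-phosphanylidene)propanal, CC(C=O)=P(c1ccccc1)(c1ccccc1)c1ccccc1
Why: Wittig reaction of a stabilised ylide, which reacts only with the aldehyde and should give the (E)-2-methyl enal.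

Step 7
Reactants: 11 (2E,6Z)-6-({[tert-butyl(dimethyl)silyl]oxy}methyl)-2-methyl-9-(2-oxo-2,5-dihydrofuran-3-yl)nona-2,6-dienal
Product: 12 3-[(3Z,7E)-4-({[tert-butyl(dimethyl)silyl]oxy}methyl)-8-methyldeca-3,7,9-trien-1-yl]furan-2(5H)-one
Conditions: Ph3PCH3Br, KN(SiMe3)2, THF, 0 °C (ylide, 1.1 equiv); then 11, −78 → −20 °C
Reagents that add atoms: methyltriphenylphosphonium bromide, C[P+](c1ccccc1)(c1ccccc1)c1ccccc1.[Br-]
Why: Wittig methylenation of the enal at low temperature with a small excess of preformed ylide, conditions under which the aldehyde should react far faster than the butenolide is deprotonated or attacked.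

Step 8
Reactants: 12 3-[(3Z,7E)-4-({[tert-butyl(dimethyl)silyl]oxy}methyl)-8-methyldeca-3,7,9-trien-1-yl]furan-2(5H)-one; 13 methacrolein (2-methylprop-2-enal)
Product: 14 (1S,2R)-2-[(3Z)-3-({[tert-butyl(dimethyl)silyl]oxy}methyl)-6-(2-oxo-2,5-dihydrofuran-3-yl)hex-3-en-1-yl]-1,3-dimethylcyclohex-3-ene-1-carbaldehyde
Conditions: (S)-diphenylprolinol-derived B-(o-tolyl)oxazaborolidine (20 mol%) protonated with Tf2NH (18 mol%), 13 (5 equiv), CH2Cl2, −78 → −40 °C
Reagents that add atoms: none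
Why: Enantioselective Diels–Alder reaction under chiral oxazaborolidinium catalysis, in which the 1-alkyl terminus of the diene directs the "ortho" regiochemistry, the formyl group reacts endo and so ends cis to the side chain (C4/C5 relative configuration), and the catalyst leaves open the face of the s-trans enal that leads to (1S,2R).

Step 9
Reactants: 14 (1S,2R)-2-[(3Z)-3-({[tert-butyl(dimethyl)silyl]oxy}methyl)-6-(2-oxo-2,5-dihydrofuran-3-yl)hex-3-en-1-yl]-1,3-dimethylcyclohex-3-ene-1-carbaldehyde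
Product: 15 (1S,2R)-2-[(3Z)-3-({[tert-butyl(dimethyl)silyl]oxy}methyl)-6-(2-oxo-2,5-dihydrofuran-3-yl)hex-3-en-1-yl]-1,3-dimethylcyclohex-3-ene-1-carboxylic acid
Conditions: NaClO2, NaH2PO4, 2-methyl-2-butene (excess), t-BuOH/H2O, 0 → 23 °C
Reagents that add atoms: sodium chlorite, [Na+].[O-]Cl=O
Why: Pinnick oxidation, which converts even a neopentyl aldehyde into the acid and spares the alkenes because 2-methyl-2-butene scavenges the hypochlorous acid.

Step 10
Reactants: 15 (1S,2R)-2-[(3Z)-3-({[tert-butyl(dimethyl)silyl]oxy}methyl)-6-(2-oxo-2,5-dihydrofuran-3-yl)hex-3-en-1-yl]-1,3-dimethylcyclohex-3-ene-1-carboxylic acid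
Product: 16 tert-butyl (1S,2R)-2-[(3Z)-3-({[tert-butyl(dimethyl)silyl]oxy}methyl)-6-(2-oxo-2,5-dihydrofuran-3-yl)hex-3-en-1-yl]-1,3-dimethylcyclohex-3-ene-1-carboxylate
Conditions: tert-butyl 2,2,2-trichloroacetimidate (3 equiv), cyclohexane/CH2Cl2 (2:1), 23 °C
Reagents that add atoms: tert-butyl 2,2,2-trichloroacetimidate, CC(C)(C)OC(=N)C(Cl)(Cl)Cl
Why: O-alkylation of the acid by the acid-activated imidate (tert-butyl cation transfer), a mechanism that is insensitive to the hindrance at C4 and mild enough for the silyl ether.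

Step 11
Reactants: 16 tert-butyl (1S,2R)-2-[(3Z)-3-({[tert-butyl(dimethyl)silyl]oxy}methyl)-6-(2-oxo-2,5-dihydrofuran-3-yl)hex-3-en-1-yl]-1,3-dimethylcyclohex-3-ene-1-carboxylate
Product: 17 tert-butyl (1S,2R)-2-[(3Z)-3-(hydroxymethyl)-6-(2-oxo-2,5-dihydrofuran-3-yl)hex-3-en-1-yl]-1,3-dimethylcyclohex-3-ene-1-carboxylate
Conditions: HF·pyridine, pyridine, THF, 0 → 23 °C
Reagents that add atoms: none
Why: Buffered fluoride cleavage of the primary silyl ether, non-basic conditions that spare the tert-butyl ester and the butenolide.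

Step 12
Reactants: 17 tert-butyl (1S,2R)-2-[(3Z)-3-(hydroxymethyl)-6-(2-oxo-2,5-dihydrofuran-3-yl)hex-3-en-1-yl]-1,3-dimethylcyclohex-3-ene-1-carboxylate
Product: 18 tert-butyl (1S,2R)-2-[(3Z)-3-formyl-6-(2-oxo-2,5-dihydrofuran-3-yl)hex-3-en-1-yl]-1,3-dimethylcyclohex-3-ene-1-carboxylate
Conditions: Dess–Martin periodinane, NaHCO3, CH2Cl2, 0 °C
Reagents that add atoms: none
Why: Dess–Martin oxidation of the allylic alcohol under buffered neutral conditions, which should preserve the (Z)-geometry of the 2-substituted enal.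

Step 13
Reactants: 18 tert-butyl (1S,2R)-2-[(3Z)-3-formyl-6-(2-oxo-2,5-dihydrofuran-3-yl)hex-3-en-1-yl]-1,3-dimethylcyclohex-3-ene-1-carboxylate
Product: 20 tert-butyl (1S,4aR,5S,6R,8aR)-6-formyl-1,4a-dimethyl-5-[2-(2-oxo-2,5-dihydrofuran-3-yl)ethyl]decahydronaphthalene-1-carboxylate, via axial-formyl C8 epimer 19 (not isolated)
Conditions: Fe(acac)3 (30 mol%), PhSiH3 (2.5 equiv, slow addition), EtOH/ethylene glycol (5:1), 0.02 M, 60 °C; then DBU (0.3 equiv), CH2Cl2, 23 °C
Reagents that add atoms: none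
Why: An iron hydride formed from Fe(acac)3 and PhSiH3 transfers a hydrogen atom to C1 of the only electron-rich alkene (C1=C10), the tertiary C10 radical adds to C9, the β-carbon of the (Z)-enal, and the α-formyl radical at C8 is reduced and protonated, after which DBU equilibrates C8 to the equatorial aldehyde. The closest known reaction type is the iron-mediated reductive olefin coupling (hydrogen-atom-transfer Giese reaction) in its intramolecular form, and the same tertiary radical closes ring B in radical polyene cyclisations. Ring B closes 6-endo-trig, because 5-exo attack would have to occur at the fully substituted α-carbon C8 and would give an unstabilised secondary radical. C10 is controlled by the ring A chair, in which the C5 arm is equatorial and the axial C19 ester shields the β face, so that C9 bonds on the α face and C20 becomes axial (trans fusion); C9 is controlled by the (Z)-geometry of the enal, which holds C11 trans to C7 and hence equatorial in the chair transition state; C8 is under thermodynamic control (formyl equatorial, trans to the C9 chain and clear of C20). The step needs hydrogen-atom transfer to C1=C10 in the presence of the enal and the butenolide, and ring closure faster than reduction of the C10 radical; the first should be secured because C1=C10 is the only alkene that gives a tertiary alkyl radical, the second by the three-atom tether to a polarity-matched acceptor together with high dilution and slow addition of the silane.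

Step 14
Reactants: 20 tert-butyl (1S,4aR,5S,6R,8aR)-6-formyl-1,4a-dimethyl-5-[2-(2-oxo-2,5-dihydrofuran-3-yl)ethyl]decahydronaphthalene-1-carboxylate
Product: 21 (1S,4aR,5S,6R,8aR)-6-formyl-1,4a-dimethyl-5-[2-(2-oxo-2,5-dihydrofuran-3-yl)ethyl]decahydronaphthalene-1-carboxylic acid
Conditions: TFA/CH2Cl2 (1:4), 0 → 23 °C
Reagents that add atoms: none
Why: Acidolysis of the tert-butyl ester by alkyl–oxygen cleavage, which does not depend on the hindrance at C4 and leaves the aldehyde (already at its thermodynamic configuration) and the butenolide intact.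

Step 15
Reactants: 21 (1S,4aR,5S,6R,8aR)-6-formyl-1,4a-dimethyl-5-[2-(2-oxo-2,5-dihydrofuran-3-yl)ethyl]decahydronaphthalene-1-carboxylic acid
Product: 22 (1S,4aR,5S,6R,8aR)-6-(hydroxymethyl)-1,4a-dimethyl-5-[2-(2-oxo-2,5-dihydrofuran-3-yl)ethyl]decahydronaphthalene-1-carboxylic acid (target)
Conditions: NaBH4 (3 equiv), MeOH/THF, −40 °C; then aqueous citric acid
Reagents that add atoms: none
Why: At low temperature borohydride should reduce the aldehyde much faster than it attacks the α-alkyl butenolide or the carboxylate, so the C17 alcohol forms without change at any stereocentre.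

**Compound list**

1 | 3,3-diethoxyprop-1-ene | C=CC(OCC)OCC | starting material
2 | 3-bromofuran-2(5H)-one | O=C1OCC=C1Br | starting material
3 | 9-(3,3-diethoxypropyl)-9-borabicyclo[3.3.1]nonane | CCOC(CCB1C2CCCC1CCC2)OCC | intermediate
4 | 3-(3,3-diethoxypropyl)furan-2(5H)-one | CCOC(CCC1=CCOC1=O)OCC | intermediate
5 | 3-(2-oxo-2,5-dihydrofuran-3-yl)propanal | O=CCCC1=CCOC1=O | intermediate
6 | 2-bromoprop-2-en-1-ol | C=C(Br)CO | starting material
7 | [(2-bromoprop-2-en-1-yl)oxy](tert-butyl)dimethylsilane | C=C(Br)CO[Si](C)(C)C(C)(C)C | intermediate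
8 | rac-3-[4-({[tert-butyl(dimethyl)silyl]oxy}methyl)-3-hydroxypent-4-en-1-yl]furan-2(5H)-one | C=C(CO[Si](C)(C)C(C)(C)C)C(O)CCC1=CCOC1=O | intermediate
9 | rac-3-[4-({[tert-butyl(dimethyl)silyl]oxy}methyl)-3-(ethenyloxy)pent-4-en-1-yl]furan-2(5H)-one | C=COC(CCC1=CCOC1=O)C(=C)CO[Si](C)(C)C(C)(C)C | intermediate
10 | (4Z)-4-({[tert-butyl(dimethyl)silyl]oxy}methyl)-7-(2-oxo-2,5-dihydrofuran-3-yl)hept-4-enal | O=CCC/C(CO[Si](C)(C)C(C)(C)C)=C/CCC1=CCOC1=O | intermediate
11 | (2E,6Z)-6-({[tert-butyl(dimethyl)silyl]oxy}methyl)-2-methyl-9-(2-oxo-2,5-dihydrofuran-3-yl)nona-2,6-dienal | O=C/C(C)=C/CC/C(CO[Si](C)(C)C(C)(C)C)=C/CCC1=CCOC1=O | intermediate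
12 | 3-[(3Z,7E)-4-({[tert-butyl(dimethyl)silyl]oxy}methyl)-8-methyldeca-3,7,9-trien-1-yl]furan-2(5H)-one | C=C/C(C)=C/CC/C(CO[Si](C)(C)C(C)(C)C)=C/CCC1=CCOC1=O | intermediate
13 | methacrolein (2-methylprop-2-enal) | CC(=C)C=O | starting material
14 | (1S,2R)-2-[(3Z)-3-({[tert-butyl(dimethyl)silyl]oxy}methyl)-6-(2-oxo-2,5-dihydrofuran-3-yl)hex-3-en-1-yl]-1,3-dimethylcyclohex-3-ene-1-carbaldehyde | CC1=CCC[C@](C)(C=O)[C@@H]1CC/C(CO[Si](C)(C)C(C)(C)C)=C/CCC1=CCOC1=O | intermediate
15 | (1S,2R)-2-[(3Z)-3-({[tert-butyl(dimethyl)silyl]oxy}methyl)-6-(2-oxo-2,5-dihydrofuran-3-yl)hex-3-en-1-yl]-1,3-dimethylcyclohex-3-ene-1-carboxylic acid | CC1=CCC[C@](C)(C(=O)O)[C@@H]1CC/C(CO[Si](C)(C)C(C)(C)C)=C/CCC1=CCOC1=O | intermediate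
16 | tert-butyl (1S,2R)-2-[(3Z)-3-({[tert-butyl(dimethyl)silyl]oxy}methyl)-6-(2-oxo-2,5-dihydrofuran-3-yl)hex-3-en-1-yl]-1,3-dimethylcyclohex-3-ene-1-carboxylate | CC1=CCC[C@](C)(C(=O)OC(C)(C)C)[C@@H]1CC/C(CO[Si](C)(C)C(C)(C)C)=C/CCC1=CCOC1=O | intermediate
17 | tert-butyl (1S,2R)-2-[(3Z)-3-(hydroxymethyl)-6-(2-oxo-2,5-dihydrofuran-3-yl)hex-3-en-1-yl]-1,3-dimethylcyclohex-3-ene-1-carboxylate | CC1=CCC[C@](C)(C(=O)OC(C)(C)C)[C@@H]1CC/C(CO)=C/CCC1=CCOC1=O | intermediate
18 | tert-butyl (1S,2R)-2-[(3Z)-3-formyl-6-(2-oxo-2,5-dihydrofuran-3-yl)hex-3-en-1-yl]-1,3-dimethylcyclohex-3-ene-1-carboxylate | CC1=CCC[C@](C)(C(=O)OC(C)(C)C)[C@@H]1CC/C(C=O)=C/CCC1=CCOC1=O | intermediate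
19 | tert-butyl (1S,4aR,5S,6S,8aR)-6-formyl-1,4a-dimethyl-5-[2-(2-oxo-2,5-dihydrofuran-3-yl)ethyl]decahydronaphthalene-1-carboxylate (formyl axial) | C[C@]12CCC[C@](C)(C(=O)OC(C)(C)C)[C@@H]1CC[C@H](C=O)[C@@H]2CCC1=CCOC1=O | intermediate
20 | tert-butyl (1S,4aR,5S,6R,8aR)-6-formyl-1,4a-dimethyl-5-[2-(2-oxo-2,5-dihydrofuran-3-yl)ethyl]decahydronaphthalene-1-carboxylate (formyl equatorial) | C[C@]12CCC[C@](C)(C(=O)OC(C)(C)C)[C@@H]1CC[C@@H](C=O)[C@@H]2CCC1=CCOC1=O | intermediate
21 | (1S,4aR,5S,6R,8aR)-6-formyl-1,4a-dimethyl-5-[2-(2-oxo-2,5-dihydrofuran-3-yl)ethyl]decahydronaphthalene-1-carboxylic acid | C[C@]12CCC[C@](C)(C(=O)O)[C@@H]1CC[C@@H](C=O)[C@@H]2CCC1=CCOC1=O | intermediate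
22 | (1S,4aR,5S,6R,8aR)-6-(hydroxymethyl)-1,4a-dimethyl-5-[2-(2-oxo-2,5-dihydrofuran-3-yl)ethyl]decahydronaphthalene-1-carboxylic acid | C[C@]12CCC[C@](C)(C(=O)O)[C@@H]1CC[C@@H](CO)[C@@H]2CCC1=CCOC1=O | target

**Step count**

Total steps: 15. Longest linear sequence: 14 (steps 1, 2 and 4 to 15; step 3 is a one-step side branch).

**Steps most likely to fail**

Step 13. The C10 radical may be reduced before it closes the ring, the iron hydride may transfer hydrogen to the enal or the butenolide, or the α-face preference at C10 may erode and give cis fusion. The fallback is a polar, silicon-directed closure that sets out from enal 11 and comes back at 20. Takai olefination of 11 (CrCl2, Me3SiCHBr2, THF) in place of step 7 should give 3-[(3Z,7E,9E)-4-({[tert-butyl(dimethyl)silyl]oxy}methyl)-8-methyl-10-(trimethylsilyl)deca-3,7,9-trien-1-yl]furan-2(5H)-one F1. The operations of steps 8 to 12 are then repeated on the silylated series. The Diels–Alder reaction with 13 should give the allylsilane aldehyde F2, with the silyl group on C2 cis to the side chain. Pinnick oxidation gives the allylsilane acid F3, trichloroacetimidate esterification the allylsilane tert-butyl ester F4, PPTS in MeOH (in place of HF·pyridine, to spare the allylsilane) the allylsilane alcohol F5, and Dess–Martin oxidation the allylsilane (Z)-enal F6. EtAlCl2 (CH2Cl2, −78 °C) then triggers an intramolecular Hosomi–Sakurai conjugate addition in which C10 attacks C9 anti to the C2–Si bond (anti SE2'), that is on the α face. After equilibration with DBU this should give tert-butyl (1S,4aR,5S,6R,8aR)-6-formyl-1,4a-dimethyl-5-[2-(2-oxo-2,5-dihydrofuran-3-yl)ethyl]-1,2,4a,5,6,7,8,8a-octahydronaphthalene-1-carboxylate F7. Diimide (2-nitrobenzenesulfonyl hydrazide, Et3N, CH2Cl2) should reduce only the disubstituted C1=C2 alkene and give 20.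

Step 8. Facial, regio- or endo-selectivity may be insufficient, or the lactone and silyl ether may sequester the catalyst. The fallback replaces catalytic enantiocontrol by resolution; it sets out from 12 and comes back at 15. An achiral Lewis acid (Me2AlCl, CH2Cl2, −78 °C) with 13 should give 14 together with its enantiomer, the (1R,2S)-aldehyde F8. Pinnick oxidation as in step 9 gives 15 together with the (1R,2S)-acid F9. The racemic acid is resolved through its diastereomeric salts with (S)-1-phenylethylamine; the (S)-1-phenylethylammonium salt of 15 F10 is isolated by fractional crystallisation (from the crystals or the mother liquor, as found) and acidified with aqueous KHSO4 to return 15.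

Step 1. The base may degrade the bromobutenolide faster than transmetallation occurs, or the alkylpalladium intermediate may undergo β-hydride elimination. The fallback is base-free; it sets out from 2 and comes back at 5. Stille coupling of 2 with allyltributylstannane (Pd(PPh3)4, PhMe, 80 °C) should give 3-(prop-2-en-1-yl)furan-2(5H)-one F11. Hydroboration with 9-BBN and oxidation with NaBO3·4H2O gives 3-(3-hydroxypropyl)furan-2(5H)-one F12, and Dess–Martin oxidation gives 5.

**Further compounds**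

F1 | step 13 | 3-[(3Z,7E,9E)-4-({[tert-butyl(dimethyl)silyl]oxy}methyl)-8-methyl-10-(trimethylsilyl)deca-3,7,9-trien-1-yl]furan-2(5H)-one | C[Si](C)(C)/C=C/C(C)=C/CC/C(CO[Si](C)(C)C(C)(C)C)=C/CCC1=CCOC1=O
F2 | step 13 | (1S,2R,5R)-2-[(3Z)-3-({[tert-butyl(dimethyl)silyl]oxy}methyl)-6-(2-oxo-2,5-dihydrofuran-3-yl)hex-3-en-1-yl]-1,3-dimethyl-5-(trimethylsilyl)cyclohex-3-ene-1-carbaldehyde | CC1=C[C@H]([Si](C)(C)C)C[C@](C)(C=O)[C@@H]1CC/C(CO[Si](C)(C)C(C)(C)C)=C/CCC1=CCOC1=O
F3 | step 13 | (1S,2R,5R)-2-[(3Z)-3-({[tert-butyl(dimethyl)silyl]oxy}methyl)-6-(2-oxo-2,5-dihydrofuran-3-yl)hex-3-en-1-yl]-1,3-dimethyl-5-(trimethylsilyl)cyclohex-3-ene-1-carboxylic acid | CC1=C[C@H]([Si](C)(C)C)C[C@](C)(C(=O)O)[C@@H]1CC/C(CO[Si](C)(C)C(C)(C)C)=C/CCC1=CCOC1=O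
F4 | step 13 | tert-butyl (1S,2R,5R)-2-[(3Z)-3-({[tert-butyl(dimethyl)silyl]oxy}methyl)-6-(2-oxo-2,5-dihydrofuran-3-yl)hex-3-en-1-yl]-1,3-dimethyl-5-(trimethylsilyl)cyclohex-3-ene-1-carboxylate | CC1=C[C@H]([Si](C)(C)C)C[C@](C)(C(=O)OC(C)(C)C)[C@@H]1CC/C(CO[Si](C)(C)C(C)(C)C)=C/CCC1=CCOC1=O
F5 | step 13 | tert-butyl (1S,2R,5R)-2-[(3Z)-3-(hydroxymethyl)-6-(2-oxo-2,5-dihydrofuran-3-yl)hex-3-en-1-yl]-1,3-dimethyl-5-(trimethylsilyl)cyclohex-3-ene-1-carboxylate | CC1=C[C@H]([Si](C)(C)C)C[C@](C)(C(=O)OC(C)(C)C)[C@@H]1CC/C(CO)=C/CCC1=CCOC1=O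
F6 | step 13 | tert-butyl (1S,2R,5R)-2-[(3Z)-3-formyl-6-(2-oxo-2,5-dihydrofuran-3-yl)hex-3-en-1-yl]-1,3-dimethyl-5-(trimethylsilyl)cyclohex-3-ene-1-carboxylate | CC1=C[C@H]([Si](C)(C)C)C[C@](C)(C(=O)OC(C)(C)C)[C@@H]1CC/C(C=O)=C/CCC1=CCOC1=O
F7 | step 13 | tert-butyl (1S,4aR,5S,6R,8aR)-6-formyl-1,4a-dimethyl-5-[2-(2-oxo-2,5-dihydrofuran-3-yl)ethyl]-1,2,4a,5,6,7,8,8a-octahydronaphthalene-1-carboxylate | C[C@]12C=CC[C@](C)(C(=O)OC(C)(C)C)[C@@H]1CC[C@@H](C=O)[C@@H]2CCC1=CCOC1=O
F8 | step 8 | (1R,2S)-2-[(3Z)-3-({[tert-butyl(dimethyl)silyl]oxy}methyl)-6-(2-oxo-2,5-dihydrofuran-3-yl)hex-3-en-1-yl]-1,3-dimethylcyclohex-3-ene-1-carbaldehyde | CC1=CCC[C@@](C)(C=O)[C@H]1CC/C(CO[Si](C)(C)C(C)(C)C)=C/CCC1=CCOC1=O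
F9 | step 8 | (1R,2S)-2-[(3Z)-3-({[tert-butyl(dimethyl)silyl]oxy}methyl)-6-(2-oxo-2,5-dihydrofuran-3-yl)hex-3-en-1-yl]-1,3-dimethylcyclohex-3-ene-1-carboxylic acid | CC1=CCC[C@@](C)(C(=O)O)[C@H]1CC/C(CO[Si](C)(C)C(C)(C)C)=C/CCC1=CCOC1=O
F10 | step 8 | (S)-1-phenylethylammonium (1S,2R)-2-[(3Z)-3-({[tert-butyl(dimethyl)silyl]oxy}methyl)-6-(2-oxo-2,5-dihydrofuran-3-yl)hex-3-en-1-yl]-1,3-dimethylcyclohex-3-ene-1-carboxylate | CC1=CCC[C@](C)(C(=O)[O-])[C@@H]1CC/C(CO[Si](C)(C)C(C)(C)C)=C/CCC1=CCOC1=O.C[C@H]([NH3+])c1ccccc1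
F11 | step 1 | 3-(prop-2-en-1-yl)furan-2(5H)-one | C=CCC1=CCOC1=O
F12 | step 1 | 3-(3-hydroxypropyl)furan-2(5H)-one | OCCCC1=CCOC1=O
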